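If you charge 3.00 equiv of X on D, count again before you call it an excess: G stands in the flask too, and E can take X as well.

| flask | D | G | X | E | temperature | remark | time |
|---|---|---|---|---|---|---|---|
| Sunday's | 42 mM | 42 mM | 3 equiv | 5.9 mM | 25 °C | run made earlier |  |
| Friday's | 42 mM | 42 mM | 3 equiv | 9.2 mM | 60 °C | run made earlier |  |
| teal | 42 mM | 42 mM | 3.00 equiv | 4.20 mM | 90 °C |  | 4.0 d |
| red | 42 mM | 42 mM | 3.00 equiv | 4.20 mM | 60 °C |  | 4.0 d |
| green | 42 mM | 42 mM | 3.00 equiv | 4.20 mM | 30 °C |  | 4.0 d |

| run | time / d | Z / % | D / % |
|---|---|---|---|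
| Sunday's | 8.00 | 0 | 49 |
| Sunday's | 25.0 | 1 | 47 |
| Sunday's | 40.0 | 2 | 47 |
| Sunday's | 80.0 | 4 | 47 |
| Sunday's | 100 | 2 | 49 |
| Friday's | 1.67 | 1 | 49 |
| Friday's | 5.00 | 6 | 45 |
| Friday's | 8.00 | 14 | 40 |
| Friday's | 12.0 | 16 | 36 |
| Friday's | 20.0 | 20 | 28 |

(scatter of a reading: 1.5 percentage points)

- X is single-handed; D and G are mirror images of each other, charged as a racemate, each of them at the stated concentration
- what was read earlier has a scatter of 1.5 percentage points, one standard deviation
- on the list of suspects stand: X + D -> Z; X + G -> J; X + E -> L; Z <-> J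
- the handed part of X does not stay in what it makes, so the products of the two hands are mirror images too

- the best flask by amount of Z, in percent of the D and G together charged; "all alike" if 1.5 percentage points covers them all (teal / red / green / all alike)
- amount of Z at the end, in percent of the D and G together charged, teal
- amount of Z at the end, in percent of the D and G together charged, red
- amount of Z at the end, in percent of the D and G together charged, green

Friday's readings look like a slow first-order loss of D. Its last Z gives a pseudo-first-order constant of 0.0255 d⁻¹.

The objection is that this constant contains [X], and [X] falls. So suppose that each X takes one E, one D or one G, and that G goes at the pace of D, which these readings can't show. For teal, red and green, the charge of X less E, D and G leaves 37.8 mM of spare X, what stands over when the others have each taken theirs. Call it S. Then, once E has taken its X, [X] = S + 2[D], and k[X][D] integrates to a simple rule: [D]/[X] falls as exp(−kSt).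

Friday's S is 32.8 mM. Its Z reading puts [D] at 25.2 mM, so k at 60 °C reads 0.262 L mol⁻¹ d⁻¹.

A second doubt is E, but in red it can claim 3.33% of X, a small correction that S already carries. Red's ratio then ends at 0.331, which gives Z of 5.75%.

The forecast names teal, with 39% for teal, 5.3% for red and 0.25% for green, and holds that “X is in large excess”. Its teal and red figures, unpicked as first-order climbs to its ceiling of 50%, hold a temperature factor of 13.5. Sunday's Z is too near the scatter to better that, so I borrow it.

But in teal [X] can't be called flat. With k of 3.54 L mol⁻¹ d⁻¹, the ratio ends at 0.202, and my teal Z is 34.7%, lower than the forecast's. Green I leave at the forecast's figure, so teal still leads.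

The flasks give 33.4% in teal, 5.83% in red and 0.243% in green, so the best is teal. Teal stands 5.6 percentage points below the forecast.

    X + D → Z (k = 0.172 L mol⁻¹ h⁻¹, Ea = 92.0 kJ mol⁻¹)
    X + G → J (k = 0.106 L mol⁻¹ h⁻¹, Ea = 76.0 kJ mol⁻¹)
    X + E → L (k = 38.4 L mol⁻¹ h⁻¹, Ea = 63.0 kJ mol⁻¹)
    Z ⇌ J (k = 0.223 h⁻¹, Ea = 118 kJ mol⁻¹)
    (constants at 90 °C)

Now take the neighbour, a flask like green kept at 55 °C. Its S is still 37.8 mM, and in that flask Z stands at 3.70%. Run backwards as on Friday's reading, the rule turns that Z into k of 0.162 L mol⁻¹ d⁻¹ at 55 °C, lower than the 0.262 L mol⁻¹ d⁻¹ read from Friday's run at 60 °C.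

The data were generated by integration for substances that don't exist, and the scatter is random.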